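3 questions came with your note, along with your hunch on the free base; here is the quick number.

| flask | electrophile | free base | gas | remark | time |
|---|---|---|---|---|---|
| alpha | 0.40 M | 0.092 M | 140 mM (held) | run made earlier |  |
| gamma | 0.40 M | 0.18 M | 140 mM (held) | run made earlier |  |
| delta | 0.40 M | 0.22 M | 140 mM (held) | run made earlier |  |
| south-east | 0.40 M | 0.120 M | 140 mM (held) |  | 40 min |
| west | 0.40 M | 0.240 M | 140 mM (held) |  | 40 min |

| run | time / min | electrophile / % | product / % |
|---|---|---|---|
| alpha | 3.00 | 100.1 | 0.7 |
| alpha | 6.00 | 97.8 | 0.5 |
| alpha | 12.0 | 96.1 | 2.2 |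
| alpha | 20.0 | 92.4 | 7.0 |
| alpha | 40.0 | 82.2 | 15.9 |
| gamma | 3.00 | 100.1 | 0 |
| gamma | 6.00 | 96.4 | 1.3 |
| gamma | 12.0 | 96.9 | 3.5 |
| gamma | 20.0 | 93.0 | 6.7 |
| gamma | 40.0 | 82.2 | 16.6 |
| delta | 8.00 | 97.3 | 2.8 |
| delta | 15.0 | 93.1 | 5.6 |
| delta | 25.0 | 91.0 | 11.4 |
| delta | 30.0 | 87.1 | 13.5 |
| delta | 40.0 | 84.3 | 17.5 |

(readings scatter by 1 percentage point)

- at the start none of the gas is in solution
- a reading or a percentage of product counts all its forms, free or not

1. part of the electrophile that has reacted at the end, south-east
2. part of the electrophile that has reacted at the end, west
3. what raising the concentration of free base from its lowest to its highest value here does to the part of the electrophile that has reacted (changes below 5 percentage points count as none) (no change / it rises / it falls)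

1. I compared the product at 40.0 min in alpha, gamma and delta: 15.9%, 16.6% and 17.5%, while the free base rose from 0.092 M to 0.22 M. Highest and lowest differ by 1.6 percentage points, with a scatter of 1 point on each reading, so I read no effect of the free base beyond the scatter.

2. In alpha and gamma the product starts late and then climbs steadily. I defined s, the steady rate, as the fraction of the charged electrophile turned into product per minute after the lag (induction period). Alpha and gamma between 20.0 min and 40.0 min gave s = 0.00470 min⁻¹.

3. Integrating a constant rate from the end of a lag L gives X = s(t − L), with X the part reacted and t the time. The mean of the 3 end readings of product put L at 4.54 min.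

4. At 40 min my line gave 16.7% for south-east and for west, with no change between them, though west's 0.240 M lies above delta's 0.22 M.

The forecast said 17%, 17% and no change: “The rate is therefore effectively zero order in free base”.

The flask gave 17.7% for south-east and 17.8% for west; the change from the lowest to the highest free base was 0.043 points, which counts as no change.

    electrophile + nucleophile → acid set free + product (k = 0.00210 M⁻¹ s⁻¹)
    nucleophile + acid set free ⇌ protonated nucleophile, settled at all times (K = 1600 M⁻¹)
    acid set free + free base ⇌ salt of the base (K = 23.0 M⁻¹, k = 0.00920 M⁻¹ s⁻¹)
    gas ⇌ nucleophile, rate k4*(csat - [nucleophile]) (kL = 7.80 × 10⁻⁴ s⁻¹)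
    free base + product ⇌ idle adduct, settled at all times (K = 41.0 M⁻¹)

South-east ended with 56.1% of its free base unbound and west with 73.4%, yet they held 0.0492 M and 0.0495 M of nucleophile. My line's 16.7% lay 1.0 point under south-east's answer. The neighbour is south-east itself, read at 150 min: s(t − L) gave 68.4% for it, and that flask reached 65.0%. Product, every form counted, then stood at 65.0%, and 13% of the charged free base remained unbound beside 35% of the charged electrophile.

(Readings and results were computed from invented constants, and the scatter is random.)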